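**Retrosynthetic overview** (locants follow the fatty-acid chain: C1 = CO2H, ring = C9–C13, OAc on C9, C=O at C12, C10=C11, pentenyl on C13)
1. The C6–C7 bond is made by a one-flask hydroboration / C(sp3)–C(sp3) Suzuki–Miyaura union of a ring-bearing vinyl carbinol (C7–C13) with methyl 6-bromohexanoate (C1–C6).
2. Enabling feature: C8 and C7 form an unbranched two-carbon arm on the fully substituted ring carbon C9. Held one oxidation level up as a vinyl group, they are the only monosubstituted alkene beside the 1,2-disubstituted ring alkene C10=C11, so boron goes to C7 alone and the extra unsaturation is removed in the same step.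
3. The cyclopentene ring (C9–C13) is not constructed; it comes from (S)-4-silyloxycyclopent-2-enone. The silyloxy centre directs vinyl addition to the ketone (sets C9) and is then oxidised to the C12 ketone (1,4-chirality relay).
4. C13–C14 is formed by α′-enolate alkylation with (Z)-1-bromopent-2-ene; the tertiary acetate and the free acid are released last (DMAP acetylation, lipase hydrolysis).
5. Ring order: one ring only, present from step 1.

Key step: step 2

Assumption: C13 is enolisable, and the epimer with the two carbon chains trans (pentenyl cis to the C9 oxygen, as in the target) is taken to be both the kinetic alkylation product and the thermodynamically preferred one.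

**Step 1**
Reactants: 1 (S)-4-[(tert-butyldimethylsilyl)oxy]cyclopent-2-en-1-one; 2 vinylmagnesium bromide
Product: 3 (1S,4S)-4-[(tert-butyldimethylsilyl)oxy]-1-ethenylcyclopent-2-en-1-ol (OH cis to OTBS)
Conditions: CeCl3, THF, −78 °C; aq. NH4Cl
Reagents that add atoms: none
Why: Imamoto-type organocerium 1,2-addition, in which the weakly basic vinyl reagent adds to the enone carbonyl without enolisation or β-elimination of the silyloxy group and enters anti to the C4 silyloxy substituent, which sets the tertiary carbinol centre (the later acetoxy carbon).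

**Step 2**
Reactants: 3 (1S,4S)-4-[(tert-butyldimethylsilyl)oxy]-1-ethenylcyclopent-2-en-1-ol; 4 methyl 6-bromohexanoate
Product: 6 methyl 8-[(1R,4S)-4-[(tert-butyldimethylsilyl)oxy]-1-hydroxycyclopent-2-en-1-yl]octanoate, via alkyl-9-BBN adduct 5 (not isolated)
Conditions: 9-BBN (2.2 equiv), THF, 0 °C to rt; then 4, Pd(OAc)2 (cat.), PCy3 (cat.), K3PO4·H2O, THF, rt
Reagents that add atoms: none
Why: 9-BBN adds its B–H bond across the only monosubstituted alkene (the vinyl group on the quaternary carbinol carbon) with boron on the terminal carbon, while the 1,2-disubstituted ring alkene, flanked by two substituted carbons, should not compete. Base turns the primary alkylborane 5 into a hydroxyborate, Pd(0)/PCy3 inserts into the C–Br bond of 4, the alkyl group moves from boron to palladium and reductive elimination forms the CH2–CH2 bond. The closest known reaction type is the B-alkyl Suzuki–Miyaura coupling of 9-alkyl-9-BBN reagents with primary alkyl bromides that carry β-hydrogens (Pd/trialkylphosphine, K3PO4·H2O). No ring is closed and no stereocentre is formed; the two carbinol centres of 3 stay untouched because the medium is basic and neither C–O bond is activated towards palladium. The step needs chemoselectivity (terminal over internal alkene), anti-Markovnikov regioselectivity and suppression of β-hydride elimination; the first two are secured by the bulk of 9-BBN next to a fully substituted carbon, the last by the bulky electron-rich phosphine. In one flask it removes the extra unsaturation and attaches six carbons with the carboxyl carbon already at the acid oxidation level, completing the eight-carbon arm.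

**Step 3**
Reactants: 6 methyl 8-[(1R,4S)-4-[(tert-butyldimethylsilyl)oxy]-1-hydroxycyclopent-2-en-1-yl]octanoate
Product: 7 methyl 8-[(1R,4S)-1,4-dihydroxycyclopent-2-en-1-yl]octanoate
Conditions: TBAF, AcOH, THF, 0 °C to rt
Reagents that add atoms: none
Why: Fluoride-mediated desilylation of the secondary allylic silyl ether, buffered with acetic acid so that the methyl ester and the diol are not exposed to strong base; no stereocentre changes.

**Step 4**
Reactants: 7 methyl 8-[(1R,4S)-1,4-dihydroxycyclopent-2-en-1-yl]octanoate
Product: 8 methyl 8-[(1R)-1-hydroxy-4-oxocyclopent-2-en-1-yl]octanoate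
Conditions: MnO2, CH2Cl2, rt
Reagents that add atoms: none
Why: Chemoselective MnO2 oxidation of the secondary allylic alcohol to the enone (the tertiary alcohol cannot be oxidised), which erases the relay stereocentre after it has fixed the quaternary carbinol configuration.

**Step 5**
Reactants: 9 (Z)-pent-2-en-1-ol
Product: 10 (Z)-1-bromopent-2-ene
Conditions: PBr3, Et2O, −10 °C
Reagents that add atoms: phosphorus tribromide, BrP(Br)Br
Why: SN2-type conversion of a primary allylic alcohol into the bromide at low temperature, which should keep the Z geometry.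

**Step 6**
Reactants: 8 methyl 8-[(1R)-1-hydroxy-4-oxocyclopent-2-en-1-yl]octanoate; 10 (Z)-1-bromopent-2-ene
Product: 13 methyl 8-[(1S,5S)-1-hydroxy-4-oxo-5-[(2Z)-pent-2-en-1-yl]cyclopent-2-en-1-yl]octanoate, via TMS ether 11 (not isolated), via alkylated TMS ether 12 (not isolated)
Conditions: TMSCl, imidazole, CH2Cl2, 0 °C; LiHMDS, THF, −78 °C; 10, DMPU, −78 to −30 °C; citric acid, MeOH/H2O, 0 °C
Reagents that add atoms: none
Why: Transient O-silylation blocks retro-aldol cleavage, LiHMDS forms the only possible (α′) ketone enolate, and SN2 enolate alkylation with the Z-allylic bromide should place the pentenyl group anti to the carbon chain on the neighbouring quaternary centre (cis to oxygen), which is also the expected stable arrangement at this epimerisable centre; mild acid then removes the TMS group.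

**Step 7**
Reactants: 13 methyl 8-[(1S,5S)-1-hydroxy-4-oxo-5-[(2Z)-pent-2-en-1-yl]cyclopent-2-en-1-yl]octanoate
Product: 14 methyl 8-[(1S,5S)-1-(acetyloxy)-4-oxo-5-[(2Z)-pent-2-en-1-yl]cyclopent-2-en-1-yl]octanoate
Conditions: Ac2O, DMAP, pyridine, CH2Cl2, rt
Reagents that add atoms: acetic anhydride, CC(=O)OC(C)=O
Why: DMAP-catalysed acyl transfer (Steglich-type acylation) to the tertiary alcohol under weakly basic, non-enolising conditions, so the neighbouring enolisable stereocentre should be kept.

**Step 8**
Reactants: 14 methyl 8-[(1S,5S)-1-(acetyloxy)-4-oxo-5-[(2Z)-pent-2-en-1-yl]cyclopent-2-en-1-yl]octanoate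
Product: 15 8-[(1S,5S)-1-(acetyloxy)-4-oxo-5-[(2Z)-pent-2-en-1-yl]cyclopent-2-en-1-yl]octanoic acid
Conditions: Candida antarctica lipase B (immobilised), phosphate buffer pH 7/acetone, 30 °C
Reagents that add atoms: water, O
Why: Lipase-catalysed ester hydrolysis at neutral pH should cleave the unhindered methyl ester while the tertiary acetate is not accepted by the enzyme, and it avoids base-induced β-elimination of the β-acetoxy ketone.

**Compound list**
1 | (S)-4-[(tert-butyldimethylsilyl)oxy]cyclopent-2-en-1-one | O=C1C=C[C@@H](O[Si](C)(C)C(C)(C)C)C1 | starting material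
2 | vinylmagnesium bromide | C=C[Mg]Br | starting material
3 | (1S,4S)-4-[(tert-butyldimethylsilyl)oxy]-1-ethenylcyclopent-2-en-1-ol | C1[C@H](O[Si](C)(C)C(C)(C)C)C=C[C@]1(C=C)O | intermediate
4 | methyl 6-bromohexanoate | COC(=O)CCCCCBr | starting material
5 | 9-{2-[(1R,4S)-4-[(tert-butyldimethylsilyl)oxy]-1-hydroxycyclopent-2-en-1-yl]ethyl}-9-borabicyclo[3.3.1]nonane | C1[C@H](O[Si](C)(C)C(C)(C)C)C=C[C@]1(CCB2C3CCCC2CCC3)O | intermediate (not isolated)
6 | methyl 8-[(1R,4S)-4-[(tert-butyldimethylsilyl)oxy]-1-hydroxycyclopent-2-en-1-yl]octanoate | C1[C@H](O[Si](C)(C)C(C)(C)C)C=C[C@]1(CCCCCCCC(=O)OC)O | intermediate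
7 | methyl 8-[(1R,4S)-1,4-dihydroxycyclopent-2-en-1-yl]octanoate | C1[C@H](O)C=C[C@]1(CCCCCCCC(=O)OC)O | intermediate
8 | methyl 8-[(1R)-1-hydroxy-4-oxocyclopent-2-en-1-yl]octanoate | C1C(=O)C=C[C@]1(CCCCCCCC(=O)OC)O | intermediate
9 | (Z)-pent-2-en-1-ol | CC/C=C\CO | starting material
10 | (Z)-1-bromopent-2-ene | CC/C=C\CBr | intermediate
11 | methyl 8-[(1R)-4-oxo-1-[(trimethylsilyl)oxy]cyclopent-2-en-1-yl]octanoate | C1C(=O)C=C[C@]1(CCCCCCCC(=O)OC)O[Si](C)(C)C | intermediate (not isolated)
12 | methyl 8-[(1S,5S)-4-oxo-5-[(2Z)-pent-2-en-1-yl]-1-[(trimethylsilyl)oxy]cyclopent-2-en-1-yl]octanoate | CC/C=C\C[C@@H]1C(=O)C=C[C@]1(CCCCCCCC(=O)OC)O[Si](C)(C)C | intermediate (not isolated)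
13 | methyl 8-[(1S,5S)-1-hydroxy-4-oxo-5-[(2Z)-pent-2-en-1-yl]cyclopent-2-en-1-yl]octanoate | CC/C=C\C[C@@H]1C(=O)C=C[C@]1(CCCCCCCC(=O)OC)O | intermediate
14 | methyl 8-[(1S,5S)-1-(acetyloxy)-4-oxo-5-[(2Z)-pent-2-en-1-yl]cyclopent-2-en-1-yl]octanoate | CC/C=C\C[C@@H]1C(=O)C=C[C@]1(CCCCCCCC(=O)OC)OC(C)=O | intermediate
15 | 8-[(1S,5S)-1-(acetyloxy)-4-oxo-5-[(2Z)-pent-2-en-1-yl]cyclopent-2-en-1-yl]octanoic acid | CC/C=C\C[C@@H]1C(=O)C=C[C@]1(CCCCCCCC(=O)O)OC(C)=O | target

**Step count**
Total steps: 8. Longest linear sequence: 7 (steps 1, 2, 3, 4, 6, 7, 8).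

**Steps most likely to fail**

Step 6 (enolate alkylation). The C-alkylation of a hindered, cross-conjugated enolate next to a quaternary centre may be slow or unselective: proton transfer, SN2′ attack on the allylic bromide, partial loss of the Z geometry, or attack on the wrong face at the new stereocentre. The fallback sets out from 11. Its lithium enolate is alkylated with the more reactive 1-bromopent-2-yne, which has no alkene geometry to lose, to give methyl 8-[(1S,5S)-4-oxo-5-(pent-2-yn-1-yl)-1-[(trimethylsilyl)oxy]cyclopent-2-en-1-yl]octanoate F1. A wrong epimer at the α-carbon can be corrected by base equilibration at this silyl ether stage. Citric acid work-up gives methyl 8-[(1S,5S)-1-hydroxy-4-oxo-5-(pent-2-yn-1-yl)cyclopent-2-en-1-yl]octanoate F2. Lindlar semi-hydrogenation (H2, Pd/CaCO3/Pb, quinoline, EtOAc) then sets the Z-alkene and comes back to the route at 13.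

Step 2 (key union). The alkyl–alkyl coupling may stall through slow boron-to-palladium transfer or β-hydride elimination, or the tertiary allylic C–O bond may ionise under Pd/boron activation. The fallback reverses the roles of the partners and sets out from 3. Hydroboration with 9-BBN (again through 5) and oxidative work-up (H2O2, NaOH) give (1R,4S)-4-[(tert-butyldimethylsilyl)oxy]-1-(2-hydroxyethyl)cyclopent-2-en-1-ol F3. Selective Appel iodination of the primary alcohol (I2, PPh3, imidazole) gives (1S,4S)-4-[(tert-butyldimethylsilyl)oxy]-1-(2-iodoethyl)cyclopent-2-en-1-ol F4. Zinc insertion into 4 (Zn dust, cat. I2, DMA) gives (6-methoxy-6-oxohexyl)zinc bromide F5. Negishi alkyl–alkyl coupling of F4 with F5 (Pd2(dba)3, PCyp3, N-methylimidazole, THF/NMP) comes back to the route at 6.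

Step 7 (tertiary acetate). Acyl transfer to the hindered tertiary alcohol may be sluggish, with retro-aldol ring opening or β-elimination competing under base. The fallback sets out from 12, which is isolated by a neutral work-up of step 6 in place of the acid treatment. The silyl ether is converted directly into the acetate with Ac2O and catalytic Bi(OTf)3 (desilylative acetylation under non-basic conditions), which comes back to the route at 14; this fallback makes no new compound (F0).

**Further compounds**
F1 | step 6 | methyl 8-[(1S,5S)-4-oxo-5-(pent-2-yn-1-yl)-1-[(trimethylsilyl)oxy]cyclopent-2-en-1-yl]octanoate | CCC#CC[C@@H]1C(=O)C=C[C@]1(CCCCCCCC(=O)OC)O[Si](C)(C)C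
F2 | step 6 | methyl 8-[(1S,5S)-1-hydroxy-4-oxo-5-(pent-2-yn-1-yl)cyclopent-2-en-1-yl]octanoate | CCC#CC[C@@H]1C(=O)C=C[C@]1(CCCCCCCC(=O)OC)O
F3 | step 2 | (1R,4S)-4-[(tert-butyldimethylsilyl)oxy]-1-(2-hydroxyethyl)cyclopent-2-en-1-ol | C1[C@H](O[Si](C)(C)C(C)(C)C)C=C[C@]1(CCO)O
F4 | step 2 | (1S,4S)-4-[(tert-butyldimethylsilyl)oxy]-1-(2-iodoethyl)cyclopent-2-en-1-ol | C1[C@H](O[Si](C)(C)C(C)(C)C)C=C[C@]1(CCI)O
F5 | step 2 | (6-methoxy-6-oxohexyl)zinc bromide | COC(=O)CCCCC[Zn]Br
F0 | step 7 | none | none
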